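**Retrosynthetic overview**

- The strategy rests on the two adjacent methyl-bearing carbons C8(C9H3)–C8'(C9'H3) in the chain ring A–C7H(ring C)–C8H(CH3)–C8'H(CH3)–C7'H2–ring D. They are read as a 3,4-fused thiolane that has lost its sulfur. C7 (acid level) and C7' (aldehyde level) are the carbonyl and acetal carbons of a 5-alkoxybutenolide.
- Late disconnections: ring A C-acyl bond (Hoesch, brings in the ring B propanoyl chain), then the five O–CH3 bonds, then C7–ring A (Friedel–Crafts on the ring C benzylic cation, sets C7).
- Middle: C7–ring C (Weinreb ketone), and C7'–ring D (Grignard addition to the lactol, then benzylic C–O hydrogenolysis).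
- Early: C8/C8' from Raney Ni desulfurisation and α-epimerisation of a cis-fused thiolane lactone, itself from [3+2] addition of thioformaldehyde S-methylide to the (5S)-menthyloxybutenolide (furfural, (+)-menthol).
- Ring order: butenolide ring (step 1), fused thiolane ring (step 3), thiolane opened (step 4), lactone re-closed on C7' arylation (step 7) and opened for good (step 8). The four benzene rings are bought.

Key step: step 3

Remark: compounds 5, 11, 18 and 22 are taken as purchased (11 as its THF solution); ring B is the 4-methoxyphenyl ring of the propanoyl chain.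

**Route**

Step 1
Reactants: 1 furfural
Product: 2 5-hydroxyfuran-2(5H)-one (racemic)
Conditions: O2, hν (visible), methylene blue (cat.), MeOH, rt
Reagents that add atoms: dioxygen, O=O
Why: Dye-sensitised photo-oxygenation, in which singlet oxygen adds [4+2] across the furan and methanol cleaves the formyl carbon from the endoperoxide as methyl formate, should give the hydroxybutenolide.

Step 2
Reactants: 2 5-hydroxyfuran-2(5H)-one; 3 (+)-menthol
Product: 4 (5S)-5-{[(1S,2R,5S)-5-methyl-2-(propan-2-yl)cyclohexyl]oxy}furan-2(5H)-one
Conditions: CSA (cat.), toluene, reflux, Dean–Stark; crystallise from petroleum ether, mother liquor re-equilibrated with CSA and recrystallised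
Reagents that add atoms: none
Why: Acid-catalysed acetalisation of the pseudo-acid gives both C5 epimers, which interconvert under acid, so crystallisation should drain the mixture into the (5S) epimer (crystallisation-induced diastereomer transformation), the mirror image of the known (5R)-(−)-menthyloxy compound.

Step 3
Reactants: 4 (5S)-menthyloxybutenolide; 5 chloromethyl trimethylsilylmethyl sulfide
Product: 7 (3S,3aS,6aR)-3-{[(1S,2R,5S)-5-methyl-2-(propan-2-yl)cyclohexyl]oxy}tetrahydro-1H,3H-thieno[3,4-c]furan-1-one (cis-fused thiolane lactone; thiolane anti to the menthyloxy group), via thioformaldehyde S-methylide 6 (not isolated)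
Conditions: 5 (2 equiv, slow addition), CsF (3 equiv), MeCN, rt
Reagents that add atoms: none
Why: Fluoride attacks the silicon of 5 and the resulting α-thio carbanion expels chloride (1,3-elimination) to give the unstabilised thiocarbonyl ylide 6, a nucleophilic 4π dipole that adds across the electron-poor C=C of 4 in a concerted suprafacial [3+2] cycloaddition. The closest known reactions are additions of this ylide to enoates, maleimides and unsaturated lactones, and the anti-selective dipolar cycloadditions of diazomethane, nitrile oxides and azomethine ylides to 5-menthyloxybutenolides. The thiolane ring is closed by the cycloaddition itself, both C–C bonds (C8–C9 and C8'–C9') forming in one step, and the cis ring fusion follows from suprafacial addition to the Z-alkene. C8' (lactone β-carbon) is set by approach of the dipole to the face opposite the C5 menthyloxy group; C8 (α-carbon) is set cis to it by the concerted addition and is left for correction in step 5. Only π-facial selectivity is needed, since the dipole is symmetrical and there is no regiochemical question, and the flat butenolide with its single acetal substituent on one face secures it. Slow release of the ylide should keep its self-condensation behind the cycloaddition.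

Step 4
Reactants: 7 cis-fused thiolane lactone
Product: 8 (3R,4S,5S)-3,4-dimethyl-5-{[(1S,2R,5S)-5-methyl-2-(propan-2-yl)cyclohexyl]oxy}dihydrofuran-2(3H)-one (cis-dimethyl lactone)
Conditions: Raney Ni (W-2, excess), EtOH, reflux
Reagents that add atoms: none
Why: Raney Ni reductive desulfurisation cleaves both C–S bonds and turns C9 and C9' into methyl groups without touching the lactone, the acetal or either stereocentre.

Step 5
Reactants: 8 cis-dimethyl lactone
Product: 9 (3S,4S,5S)-3,4-dimethyl-5-{[(1S,2R,5S)-5-methyl-2-(propan-2-yl)cyclohexyl]oxy}dihydrofuran-2(3H)-one (all-trans lactone)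
Conditions: DBU (0.5 equiv), toluene, 80 °C; residual cis isomer separated and recycled
Reagents that add atoms: none
Why: Base-mediated epimerisation through the lactone enolate equilibrates C8 only, and the 3,4-trans-4,5-trans lactone should dominate because the eclipsed cis-dimethyl interaction is removed, while the non-nucleophilic amidine leaves the acyl acetal intact.

Step 6
Reactants: 9 all-trans lactone
Product: 10 (3S,4S)-5-hydroxy-3,4-dimethyldihydrofuran-2(3H)-one (lactol, anomer mixture)
Conditions: TFA/H2O (4:1), rt; (+)-menthol recovered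
Reagents that add atoms: water, O
Why: Acid hydrolysis of the acyl acetal (pseudo-ester) releases the auxiliary and gives the pseudo-acid lactol, in which the aldehyde stays masked in the ring so that C8' is shielded from enolisation.

Step 7
Reactants: 10 lactol; 11 4-methoxyphenylmagnesium bromide
Product: 13 (3S,4S)-5-(4-methoxyphenyl)-3,4-dimethyldihydrofuran-2(3H)-one (C5 epimers), via hydroxy acid 12 (not isolated)
Conditions: 11 (2.5 equiv), THF, −40 → 0 °C; then 2 M HCl, rt
Reagents that add atoms: none
Why: Grignard addition to a pseudo-acid: the first equivalent deprotonates and opens the lactol to the aldehyde carboxylate, the second adds to the aldehyde, and acid closes 12 to the γ-aryl lactone, whose new C7' centre is removed in the next step.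

Step 8
Reactants: 13 γ-aryl lactone
Product: 14 (2S,3R)-4-(4-methoxyphenyl)-2,3-dimethylbutanoic acid
Conditions: H2 (3 atm), 10% Pd/C, AcOH, HClO4 (cat.), rt
Reagents that add atoms: none
Why: Catalytic hydrogenolysis of the benzylic C–O bond of a γ-aryl-γ-butyrolactone, helped by the para-methoxy group and acid, gives the 4-arylbutanoic acid on the metal surface without a free cation, so C8' is not at risk.

Step 9
Reactants: 14 acid
Product: 15 (2S,3R)-N-methoxy-4-(4-methoxyphenyl)-N,2,3-trimethylbutanamide (Weinreb amide)
Conditions: MeNHOMe·HCl, EDC·HCl, HOBt, N-methylmorpholine, CH2Cl2, 0 °C → rt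
Reagents that add atoms: N,O-dimethylhydroxylamine hydrochloride, CNOC.Cl
Why: Carbodiimide amide coupling through the HOBt ester gives the Weinreb amide, and an α-alkyl acid without an α-heteroatom should not epimerise under these conditions.

Step 10
Reactants: 15 Weinreb amide; 11 4-methoxyphenylmagnesium bromide
Product: 16 (2S,3R)-1,4-bis(4-methoxyphenyl)-2,3-dimethylbutan-1-one
Conditions: 11 (1.5 equiv), THF, 0 °C; then cold 1 M HCl
Reagents that add atoms: none
Why: Weinreb ketone synthesis, in which the chelated tetrahedral adduct stops at mono-addition and releases the aryl ketone only on the cold acidic quench, which keeps C8 from enolising.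

Step 11
Reactants: 16 ketone
Product: 17 (2S,3R)-1,4-bis(4-methoxyphenyl)-2,3-dimethylbutan-1-ol (C1 epimers)
Conditions: NaBH4, MeOH, 0 °C
Reagents that add atoms: none
Why: Borohydride reduction of the aryl ketone; both carbinol epimers are acceptable because C7 is ionised in the next step.

Step 12
Reactants: 17 benzylic alcohol; 18 1,3,5-trimethoxybenzene
Product: 20 2-[(1R,2S,3R)-1,4-bis(4-methoxyphenyl)-2,3-dimethylbutyl]-1,3,5-trimethoxybenzene, via benzylic cation 19 (not isolated)
Conditions: 18 (5 equiv), HBF4·OEt2 (1.1 equiv), CH2Cl2, −78 → −40 °C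
Reagents that add atoms: none
Why: Acid ionises either epimer of 17 to the para-methoxybenzylic cation 19, which should hold the C8–H bond in the cation plane on the ring C side to avoid A1,3 strain, so that Friedel–Crafts attack of the symmetrical arene passes the C9 methyl and avoids the C8' branch, which corresponds to 7R (substrate-controlled 1,2-induction as in diastereoselective Friedel–Crafts alkylations of α-branched benzylic cations).

Step 13
Reactants: 20 pentamethyl ether
Product: 21 2-[(1R,2S,3R)-1,4-bis(4-hydroxyphenyl)-2,3-dimethylbutyl]benzene-1,3,5-triol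
Conditions: BBr3 (10 equiv), CH2Cl2, −78 °C → rt; then ice/H2O
Reagents that add atoms: none
Why: BBr3 cleavage of aryl methyl ethers (boron complexation, bromide attack on methyl) should free all five phenols, and the three C–H stereocentres carry no leaving group.

Step 14
Reactants: 21 pentaphenol; 22 3-(4-methoxyphenyl)propanenitrile
Product: 24 1-{3-[(1R,2S,3R)-1,4-bis(4-hydroxyphenyl)-2,3-dimethylbutyl]-2,4,6-trihydroxyphenyl}-3-(4-methoxyphenyl)propan-1-one (target), via ketiminium chloride 23 (not isolated)
Conditions: 22 (1.2 equiv), ZnCl2, HCl (g), Et2O, 0 °C; then H2O, 80 °C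
Reagents that add atoms: water, O
Why: Hoesch acylation, in which the HCl/ZnCl2-activated nitrile C-acylates ring A, by far the most nucleophilic arene present and carrying two equivalent free positions, and hydrolysis of 23 gives the ketone; the acyl group deactivates ring A against a second acylation and the ring B methyl ether is never exposed to BBr3.

**Compound list**

1 | furfural | O=Cc1ccco1 | starting material
2 | 5-hydroxyfuran-2(5H)-one (racemic) | O=C1C=CC(O)O1 | intermediate
3 | (+)-menthol | CC(C)[C@H]1CC[C@H](C)C[C@@H]1O | starting material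
4 | (5S)-5-{[(1S,2R,5S)-5-methyl-2-(propan-2-yl)cyclohexyl]oxy}furan-2(5H)-one | O=C1C=C[C@@H](O[C@H]2C[C@@H](C)CC[C@@H]2C(C)C)O1 | intermediate
5 | chloromethyl trimethylsilylmethyl sulfide | C[Si](C)(C)CSCCl | starting material
6 | thioformaldehyde S-methylide | [CH2-][S+]=C | intermediate
7 | (3S,3aS,6aR)-3-(menthyloxy)tetrahydro-1H,3H-thieno[3,4-c]furan-1-one, cis-fused | O=C1O[C@H](O[C@H]2C[C@@H](C)CC[C@@H]2C(C)C)[C@H]3CSC[C@@H]13 | intermediate
8 | (3R,4S,5S)-3,4-dimethyl-5-(menthyloxy)dihydrofuran-2(3H)-one, cis-dimethyl | O=C1O[C@H](O[C@H]2C[C@@H](C)CC[C@@H]2C(C)C)[C@@H](C)[C@H]1C | intermediate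
9 | (3S,4S,5S)-3,4-dimethyl-5-(menthyloxy)dihydrofuran-2(3H)-one, all-trans | O=C1O[C@H](O[C@H]2C[C@@H](C)CC[C@@H]2C(C)C)[C@@H](C)[C@@H]1C | intermediate
10 | (3S,4S)-5-hydroxy-3,4-dimethyldihydrofuran-2(3H)-one (anomer mixture) | O=C1OC(O)[C@@H](C)[C@@H]1C | intermediate
11 | 4-methoxyphenylmagnesium bromide | COc1ccc([Mg]Br)cc1 | starting material
12 | (2S,3S)-4-hydroxy-4-(4-methoxyphenyl)-2,3-dimethylbutanoic acid (C4 epimers) | OC(=O)[C@@H](C)[C@H](C)C(O)c1ccc(OC)cc1 | intermediate
13 | (3S,4S)-5-(4-methoxyphenyl)-3,4-dimethyldihydrofuran-2(3H)-one (C5 epimers) | O=C1OC(c2ccc(OC)cc2)[C@@H](C)[C@@H]1C | intermediate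
14 | (2S,3R)-4-(4-methoxyphenyl)-2,3-dimethylbutanoic acid | OC(=O)[C@@H](C)[C@H](C)Cc1ccc(OC)cc1 | intermediate
15 | (2S,3R)-N-methoxy-4-(4-methoxyphenyl)-N,2,3-trimethylbutanamide | CON(C)C(=O)[C@@H](C)[C@H](C)Cc1ccc(OC)cc1 | intermediate
16 | (2S,3R)-1,4-bis(4-methoxyphenyl)-2,3-dimethylbutan-1-one | COc1ccc(cc1)C(=O)[C@@H](C)[C@H](C)Cc1ccc(OC)cc1 | intermediate
17 | (2S,3R)-1,4-bis(4-methoxyphenyl)-2,3-dimethylbutan-1-ol (C1 epimers) | COc1ccc(cc1)C(O)[C@@H](C)[C@H](C)Cc1ccc(OC)cc1 | intermediate
18 | 1,3,5-trimethoxybenzene | COc1cc(OC)cc(OC)c1 | starting material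
19 | (2R,3R)-1,4-bis(4-methoxyphenyl)-2,3-dimethylbutan-1-ylium (benzylic cation) | COc1ccc(cc1)[CH+][C@@H](C)[C@H](C)Cc1ccc(OC)cc1 | intermediate
20 | 2-[(1R,2S,3R)-1,4-bis(4-methoxyphenyl)-2,3-dimethylbutyl]-1,3,5-trimethoxybenzene | COc1cc(OC)c(c(OC)c1)[C@@H](c1ccc(OC)cc1)[C@@H](C)[C@H](C)Cc1ccc(OC)cc1 | intermediate
21 | 2-[(1R,2S,3R)-1,4-bis(4-hydroxyphenyl)-2,3-dimethylbutyl]benzene-1,3,5-triol | Oc1cc(O)c(c(O)c1)[C@@H](c1ccc(O)cc1)[C@@H](C)[C@H](C)Cc1ccc(O)cc1 | intermediate
22 | 3-(4-methoxyphenyl)propanenitrile | COc1ccc(CCC#N)cc1 | starting material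
23 | ketiminium chloride of the target ketone | COc1ccc(CCC(=[NH2+])c2c(O)cc(O)c([C@@H](c3ccc(O)cc3)[C@@H](C)[C@H](C)Cc3ccc(O)cc3)c2O)cc1.[Cl-] | intermediate
24 | 1-{3-[(1R,2S,3R)-1,4-bis(4-hydroxyphenyl)-2,3-dimethylbutyl]-2,4,6-trihydroxyphenyl}-3-(4-methoxyphenyl)propan-1-one | COc1ccc(CCC(=O)c2c(O)cc(O)c([C@@H](c3ccc(O)cc3)[C@@H](C)[C@H](C)Cc3ccc(O)cc3)c2O)cc1 | target

**Step count**

Total steps: 14. Longest linear sequence: 14 steps (1 to 24).

**Steps most likely to fail**

1. Step 3 (key step). The ylide may condense with itself faster than it adds to the butenolide, fluoride may epimerise or degrade the acetal carbon before cycloaddition, or facial discrimination may be incomplete. The fallback sets out from 4 and returns at 9, and introduces the two methyl carbons one after the other instead of by cycloaddition. Tris(methylsulfanyl)methyllithium F1 (from tris(methylsulfanyl)methane and n-BuLi, THF, −78 °C) should add 1,4 to 4 anti to the menthyloxy group. Trapping the lactone enolate with MeI (DMPU) trans to the new substituent should give (3S,4S,5S)-3-methyl-5-(menthyloxy)-4-[tris(methylsulfanyl)methyl]dihydrofuran-2(3H)-one F2. Raney Ni in EtOH then reduces the C(SMe)3 group to the C9' methyl and gives 9 directly, already trans, so steps 4 and 5 are not needed.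

2. Step 12. Facial discrimination between the C9 methyl and the C8' branch in the open-chain cation may be weak. The cation may also lose the C8 proton, which would scramble C8, or be intercepted at the ipso carbon of ring D. The fallback sets out from 16 and returns at 20, and makes the C7–H bond last instead of the C7–aryl bond. 2,4,6-Trimethoxyphenyllithium F3 (from 18 and n-BuLi, THF, 0 °C) is added to 16 with CeCl3 at −78 °C to suppress enolisation, giving (2S,3R)-1,4-bis(4-methoxyphenyl)-2,3-dimethyl-1-(2,4,6-trimethoxyphenyl)butan-1-ol F4. Ionic hydrogenation (Et3SiH, TFA, CH2Cl2, −78 → 0 °C) then reduces the diaryl cation. That cation is conjugated mainly with the trioxygenated ring A, whose ortho-methoxy group should hold the C8–H bond in plane on the ring A side, so that the small hydride donor enters past the C9 methyl and again leads to 7R in 20.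

3. Step 13. Protonation of the very electron-rich ring A at its ipso carbon may cleave or epimerise the C7–ring A bond (retro-Friedel–Crafts), and the two flanked ortho ethers may cleave slowly, giving partly methylated material. The fallback sets out from 16 and returns at 21, and removes the methyl ethers before ring A is attached. BBr3 (CH2Cl2, −78 → 0 °C) on 16 should give (2S,3R)-1,4-bis(4-hydroxyphenyl)-2,3-dimethylbutan-1-one F5. NaBH4 in MeOH then gives (2S,3R)-1,4-bis(4-hydroxyphenyl)-2,3-dimethylbutan-1-ol F6 (C1 epimers). Its para-hydroxybenzylic cation (quinone methide) is captured by excess phloroglucinol under mild acid (p-TsOH cat., dioxane, rt) with the same facial argument as in step 12, giving 21 without any methyl ether on ring A.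

**Further compounds**

F1 | step 3 | tris(methylsulfanyl)methyllithium | [Li]C(SC)(SC)SC
F2 | step 3 | (3S,4S,5S)-3-methyl-5-(menthyloxy)-4-[tris(methylsulfanyl)methyl]dihydrofuran-2(3H)-one | O=C1O[C@H](O[C@H]2C[C@@H](C)CC[C@@H]2C(C)C)[C@@H](C(SC)(SC)SC)[C@@H]1C
F3 | step 12 | 2,4,6-trimethoxyphenyllithium | [Li]c1c(OC)cc(OC)cc1OC
F4 | step 12 | (2S,3R)-1,4-bis(4-methoxyphenyl)-2,3-dimethyl-1-(2,4,6-trimethoxyphenyl)butan-1-ol (C1 epimers) | COc1cc(OC)c(c(OC)c1)C(O)(c1ccc(OC)cc1)[C@@H](C)[C@H](C)Cc1ccc(OC)cc1
F5 | step 13 | (2S,3R)-1,4-bis(4-hydroxyphenyl)-2,3-dimethylbutan-1-one | Oc1ccc(cc1)C(=O)[C@@H](C)[C@H](C)Cc1ccc(O)cc1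
F6 | step 13 | (2S,3R)-1,4-bis(4-hydroxyphenyl)-2,3-dimethylbutan-1-ol (C1 epimers) | Oc1ccc(cc1)C(O)[C@@H](C)[C@H](C)Cc1ccc(O)cc1
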